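## Retrosynthetic overview

1. The C10–C11 bond is cut by a Sonogashira coupling between a terminal alkynyl oxolane and an (E)-alkenyl iodide that already carries the (E,E)-bromodiene (C–I reacts before dienyl C–Br).
2. The alkyne comes from a trans-oxolane-2-carbaldehyde dimethyl acetal by one-carbon homologation.
3. The acetal comes from oxidative ring contraction of a 2-substituted 3,4-dihydro-2H-pyran: the ring oxygen makes a 1,2-shift under control of a chiral aryl-λ3-iodane, which sets the second stereocentre.
4. The dihydropyran comes from Rh-vinylidene cycloisomerisation of an (R)-alkynol, itself made by catalytic asymmetric addition of an ester-bearing dialkylzinc to pent-4-ynal (first stereocentre).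
5. Ring order: six-membered enol ether first, then contraction to the only ring of the target, the oxolane. The bromodiene arm is built separately from oct-1-en-7-yne (hydrozirconation/iodination, cross-metathesis, Takai olefination).

Assumption: pent-4-ynal, oct-1-en-7-yne, methyl 4-iodobutanoate and anhydrous CrBr2 are bought as such; the target as drawn is the trans-2,5-disubstituted oxolane, (2R,5S).

## Route

Step 1
Reactants: 1 methyl 4-iodobutanoate; 2 pent-4-ynal
Product: 4 methyl (5R)-5-hydroxynon-8-ynoate, via bis(4-methoxy-4-oxobutyl)zinc 3 (not isolated)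
Conditions: 1 (3 equiv), Et2Zn (neat), CuI (0.3 mol%), 50 °C, then strip EtI/Et2Zn in vacuo; Ti(OiPr)4 (2 equiv), (1S,2S)-N,N'-bis(trifluoromethanesulfonyl)cyclohexane-1,2-diamine (8 mol%), 2, toluene, −20 °C; sat. aq. NH4Cl, cold
Reagents that add atoms: none
Why: Iodine–zinc exchange gives the ester-bearing dialkylzinc, and the Ti(OiPr)4/bis-triflamide-catalysed enantioselective organozinc addition (Knochel type) sets the carbinol centre as R by Re-face alkyl transfer, the ligand being the antipode of the one that gives Si-face addition of Et2Zn to benzaldehyde; the alkyne C–H and the ester are inert to the dialkylzinc at −20 °C.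

Step 2
Reactants: 4 methyl (5R)-5-hydroxynon-8-ynoate
Product: 5 methyl 4-[(2R)-3,4-dihydro-2H-pyran-2-yl]butanoate
Conditions: [Rh(cod)Cl]2 (2.5 mol%), (4-FC6H4)3P (25 mol%), DMF, 85 °C; chromatography on Et3N-washed silica
Reagents that add atoms: none
Why: The terminal alkyne forms a rhodium vinylidene that the hydroxyl attacks at the terminal carbon (anti-Markovnikov, endo cycloisomerisation of a bis-homopropargylic alcohol), closing the six-membered enol ether without touching the carbinol centre.

Step 3
Reactants: 5 methyl 4-[(2R)-3,4-dihydro-2H-pyran-2-yl]butanoate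
Product: 6 methyl 4-[(2R,5S)-5-(dimethoxymethyl)oxolan-2-yl]butanoate
Conditions: dimethyl (2R,2'R)-2,2'-{[2-(diacetoxy-λ3-iodanyl)-1,3-phenylene]bis(oxy)}dipropanoate (1.2 equiv), MeOH (10 equiv), BF3·OEt2 (20 mol%), CH2Cl2, −78 → −40 °C; Et3N quench
Reagents that add atoms: methanol, CO
Why: Proposed new method: the chiral aryl-λ3-iodane (trivalent iodine) attacks the enol-ether β-carbon of 5 on the face anti to the side chain under control of its twofold-symmetric lactate arms, MeOH caps the oxocarbenium carbon, and the ring oxygen, antiperiplanar to the equatorial C–I bond, then shifts to the iodine-bearing carbon with inversion as the aryl iodide leaves (reductive 1,2-shift, six- to five-membered ring), the exocyclic oxocarbenium being trapped by MeOH as the dimethyl acetal, so anti attack plus inversion gives the 2,5-trans oxolane with the new centre S; the closest known chemistry is the Tl(NO3)3- or PhI(OH)OTs-mediated oxidative ring contraction of glycals and dihydropyrans to tetrahydrofurfural acetals and the lactate-based aryl-λ3-iodane enantioselective oxidative rearrangements of aryl alkenes, neither of which has been shown with reagent-controlled face selection on a simple chiral cyclic enol ether.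

Step 4
Reactants: 6 methyl 4-[(2R,5S)-5-(dimethoxymethyl)oxolan-2-yl]butanoate
Product: 8 methyl 4-[(2R,5S)-5-ethynyloxolan-2-yl]butanoate, via oxolane aldehyde 7 (not isolated)
Conditions: (a) TFA/H2O, CHCl3, 0 °C, NaHCO3 work-up; (b) crude 7, dimethyl (1-diazo-2-oxopropyl)phosphonate (1.3 equiv), K2CO3 (2 equiv), MeOH, 0 °C → rt
Reagents that add atoms: dimethyl (1-diazo-2-oxopropyl)phosphonate (Ohira–Bestmann reagent), CC(=O)C(=[N+]=[N-])P(=O)(OC)OC
Why: Acid hydrolysis frees the aldehyde and Seyferth–Gilbert homologation with the Ohira–Bestmann reagent (alkylidene carbene, 1,2-hydride shift) gives the terminal alkyne under K2CO3/MeOH, which is mild enough to keep the α-alkoxy centre and the methyl ester (degenerate exchange in MeOH).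

Step 5
Reactants: 9 oct-1-en-7-yne
Product: 11 (1E)-1-iodoocta-1,7-diene, via alkenylzirconocene chloride 10 (not isolated)
Conditions: Cp2Zr(H)Cl (1.1 equiv), CH2Cl2, rt; then I2 (1.05 equiv), 0 °C
Reagents that add atoms: iodine, II
Why: Hydrozirconation is syn, terminal-selective and much faster on the terminal alkyne than on the terminal alkene, and iodinolysis of the C–Zr bond goes with retention to the E-iodide.

Step 6
Reactants: 11 (1E)-1-iodoocta-1,7-diene; 12 (2E)-but-2-enal
Product: 13 (2E,8E)-9-iodonona-2,8-dienal
Conditions: 12 (5 equiv), second-generation Hoveyda–Grubbs catalyst RuCl2(H2IMes)(=CH-C6H4-2-OiPr) (3 mol%), CH2Cl2, 40 °C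
Reagents that add atoms: none
Why: Olefin cross-metathesis of a terminal alkene with excess crotonaldehyde gives the E-enal under thermodynamic control, and the internal alkenyl iodide is a spectator.

Step 7
Reactants: 13 (2E,8E)-9-iodonona-2,8-dienal
Product: 14 (1E,3E,9E)-1-bromo-10-iododeca-1,3,9-triene
Conditions: CHBr3 (2 equiv), CrBr2 (6 equiv), THF, 0 °C → rt, dark
Reagents that add atoms: bromoform, BrC(Br)Br
Why: Takai olefination, in which the geminal dichromium species from CHBr3 and divalent chromium adds to the aldehyde and eliminates to the E-bromoalkene; CrBr2 avoids bromide/chloride scrambling, and the alkenyl iodide does not react with chromium without a nickel co-catalyst.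

Step 8
Reactants: 8 methyl 4-[(2R,5S)-5-ethynyloxolan-2-yl]butanoate; 14 (1E,3E,9E)-1-bromo-10-iododeca-1,3,9-triene
Product: 15 methyl 4-[(2R,5S)-5-[(3E,9E,11E)-12-bromododeca-3,9,11-trien-1-yn-1-yl]oxolan-2-yl]butanoate
Conditions: 14 (1.1 equiv), Pd(PPh3)4 (5 mol%), CuI (10 mol%), Et3N (3 equiv), degassed THF, 0 °C → rt
Reagents that add atoms: none
Why: Sonogashira coupling, in which zerovalent palladium inserts into the alkenyl C–I bond far faster than into the dienyl C–Br bond at or below room temperature, with retention of the E geometry and no effect on either stereocentre.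

## Compound list

1 | methyl 4-iodobutanoate | COC(=O)CCCI | starting material
2 | pent-4-ynal | O=CCCC#C | starting material
3 | bis(4-methoxy-4-oxobutyl)zinc | COC(=O)CCC[Zn]CCCC(=O)OC | intermediate
4 | methyl (5R)-5-hydroxynon-8-ynoate | COC(=O)CCC[C@@H](O)CCC#C | intermediate
5 | methyl 4-[(2R)-3,4-dihydro-2H-pyran-2-yl]butanoate | COC(=O)CCC[C@@H]1CCC=CO1 | intermediate
6 | methyl 4-[(2R,5S)-5-(dimethoxymethyl)oxolan-2-yl]butanoate | COC(=O)CCC[C@@H]1CC[C@@H](C(OC)OC)O1 | intermediate
7 | methyl 4-[(2R,5S)-5-formyloxolan-2-yl]butanoate | COC(=O)CCC[C@@H]1CC[C@@H](C=O)O1 | intermediate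
8 | methyl 4-[(2R,5S)-5-ethynyloxolan-2-yl]butanoate | COC(=O)CCC[C@@H]1CC[C@@H](C#C)O1 | intermediate
9 | oct-1-en-7-yne | C=CCCCCC#C | starting material
10 | chlorobis(cyclopentadienyl)[(1E)-octa-1,7-dien-1-yl]zirconium | C=CCCCC/C=C/[Zr](Cl)(C1C=CC=C1)C1C=CC=C1 | intermediate
11 | (1E)-1-iodoocta-1,7-diene | C=CCCCC/C=C/I | intermediate
12 | (2E)-but-2-enal | C/C=C/C=O | starting material
13 | (2E,8E)-9-iodonona-2,8-dienal | O=C/C=C/CCCC/C=C/I | intermediate
14 | (1E,3E,9E)-1-bromo-10-iododeca-1,3,9-triene | Br/C=C/C=C/CCCC/C=C/I | intermediate
15 | methyl 4-[(2R,5S)-5-[(3E,9E,11E)-12-bromododeca-3,9,11-trien-1-yn-1-yl]oxolan-2-yl]butanoate | COC(=O)CCC[C@@H]1CC[C@@H](C#C/C=C/CCCC/C=C/C=C/Br)O1 | target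

## Step count and risks

Total steps: 8. Longest linear sequence: 5 (steps 1, 2, 3, 4, 8); the bromodiene arm (steps 5–7) joins at step 8.

Step 3 is the most likely to fail. Stereoelectronically preferred axial attack on the half-chair with the side chain pseudo-equatorial would put iodine syn to the side chain and lead to the cis oxolane, so the reagent must override the substrate. The (R,R) reagent is written here without proof of its sense of induction; the antipodal reagent is the first thing to try. Acid-catalysed addition of MeOH to the enol ether is the main side reaction. The fallback uses known chemistry and sets out from 4. Semi-hydrogenation (H2, Pd/CaCO3 poisoned with Pb(OAc)2, quinoline, EtOAc) gives methyl (5R)-5-hydroxynon-8-enoate F1. Mukaiyama aerobic oxidative cyclisation (Co(modp)2, the divalent cobalt bis(1-morpholinocarbamoyl-4,4-dimethylpentane-1,3-dionate), 10 mol%, O2, tBuOOH cat., iPrOH, 50 °C) gives the trans isomer methyl 4-[(2R,5S)-5-(hydroxymethyl)oxolan-2-yl]butanoate F2. Dess–Martin oxidation then returns to the route at aldehyde 7, which enters step 4 at stage (b).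

Step 2 is the second risk. The free δ-hydroxy ester can lactonise at 85 °C, and exo attack would give the alkylidene oxolane. The fallback sets out from 4 and builds the enol ether by hydration and elimination instead. Anti-Markovnikov alkyne hydration (CpRu(MeCN)3PF6 with 5,5'-bis(trifluoromethyl)-2,2'-bipyridine, H2O, NMP, rt) gives the aldehyde, which closes to the lactol methyl 4-[(2S)-6-hydroxyoxan-2-yl]butanoate F3 (anomer mixture; same spatial arrangement as in 5, the descriptor changes only through CIP ranking). MsCl/Et3N in CH2Cl2, 0 °C → reflux, eliminates to rejoin the route at 5.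

Step 8 is the third risk. The dienyl bromide of 14 or of the product may start to react with palladium, and the product is light- and metal-sensitive. The fallback installs the bromide last. It sets out from 8 and 13, which are coupled under the same Pd(PPh3)4/CuI/Et3N conditions (only one carbon–halogen bond present) to give methyl 4-[(2R,5S)-5-[(3E,9E)-11-oxoundeca-3,9-dien-1-yn-1-yl]oxolan-2-yl]butanoate F4. Takai olefination of F4 (CHBr3, CrBr2, THF) comes back to the route at 15.

## Further compounds

F1 | step 3 | methyl (5R)-5-hydroxynon-8-enoate | COC(=O)CCC[C@@H](O)CCC=C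
F2 | step 3 | methyl 4-[(2R,5S)-5-(hydroxymethyl)oxolan-2-yl]butanoate | COC(=O)CCC[C@@H]1CC[C@@H](CO)O1
F3 | step 2 | methyl 4-[(2S)-6-hydroxyoxan-2-yl]butanoate | COC(=O)CCC[C@@H]1CCCC(O)O1
F4 | step 8 | methyl 4-[(2R,5S)-5-[(3E,9E)-11-oxoundeca-3,9-dien-1-yn-1-yl]oxolan-2-yl]butanoate | COC(=O)CCC[C@@H]1CC[C@@H](C#C/C=C/CCCC/C=C/C=O)O1
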